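Remark on the chemistry: the carbinol carbons formed in steps 6, 10 and 13 and the silyl-bearing C4 of 14 are expected as epimer mixtures. Each is later oxidised, deoxygenated or desilylated, so they are drawn without configuration and carried on unseparated. Chroman numbering (O1, C2 … C8a) is used throughout, with pinane atoms primed.

## Analysis of the target

Euglobal G3 (25) is a chroman whose C2 is also C2' of a pinane, so a dihydropyran ring is spiro-joined to a bicyclo[3.1.1]heptane that contains a cyclobutane. The benzene ring is fully substituted: hydroxyls at C5 and C7, an isovaleryl ketone at C6 between them, a formyl group at C8 between the C7 hydroxyl and O1, and the two fusion carbons C4a and C8a. There are three stereocentres. The bridgeheads C1' and C5' come unchanged from (−)-β-pinene; at the spiro carbon O1 lies anti to the gem-dimethyl bridge and C3 syn to it, which is the arrangement obtained when oxygen adds to the exocyclic alkene of β-pinene from its open face. The sensitive element is the O1–C2 bond, a tertiary alkyl aryl ether next to the cyclobutane: ionisation gives the 2-pinanyl cation and from it ring-opened or rearranged skeletons. The aldehyde, the chelated phenols and the α-methylene of the ortho-hydroxyaryl ketone further limit late acid and electrophile chemistry. The two hard problems are making that ether with defined configuration without positive charge at C2, and telling C6 from C8, which are both flanked by two oxygens. The strategy rests on the pyran ring (O1, C2, C3, C4, C4a, C8a): without C4 it is a five-membered furanone whose C3 ketone sits on the arene at C4a, ortho to C8a. That ketone can activate C8a for ether formation and afterwards accept the missing carbon between C3 and C4a.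

## Retrosynthetic reasoning

**Arene substituents (25 ⇒ 24 ⇒ 23 ⇒ 21 ⇒ 18 + 19).** The two acetal protecting groups of 24 are removed last. The ketone of 24 is taken back to the carbinol 23, and the C8–CHO bond of 23 is cut to give 21. The C6–C(carbinol) bond of 21 is then cut to give the bis(methoxymethyl) chroman 18 and 3-methylbutanal 19. Both bonds are cut at the arene because 18 has only two ring hydrogens and directed lithiation can tell them apart: C6–H lies between two chelating acetal ethers, C8–H between one of them and O1. The gain is that both carbonyl groups enter under basic conditions, which the tertiary ether tolerates.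

**C3 oxygen (18 ⇒ 17 ⇒ 16 ⇒ 15).** A carbonyl is placed at C3 of 18, giving chromanone 15, to be removed forward by reduction to 16 and radical deoxygenation of xanthate 17. The ketone is put there because it is the handle of the ring expansion and because, while present, it keeps the neighbouring spiro carbon from ionising.

**Key disconnection (15 ⇒ 12 + 13).** The C4–C4a and C3–C4 bonds are cut, which removes C4 and leaves the spiro coumaranone 12 and the one-carbon donor 13. This is preferred to cutting O1–C2 or O1–C8a of the six-membered ring, because neither of those closures has an activating group. In 12 the ketone is conjugated to the arene and ortho to the ether carbon. The forward reaction has to insert one carbon between C3 and the arene by an aryl shift, without touching the spiro centre.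

**Furanone ring (12 ⇒ 11 ⇒ 10 ⇒ 9 ⇒ 8 + 7).** In 12 the aryl C–O bond is cut, not the bond from oxygen to the pinane, so that oxygen stays on C2' throughout. Forward, the tertiary alkoxide of 11, released from silyl ether 10, displaces fluoride ortho to the ketone. The aryl–carbonyl bond of 10 is then cut via carbinol 9 to the aryllithium 8 and the silyloxy aldehyde 7. This makes the convergence point a simple carbonyl addition.

**Fragments (7 ⇒ 6 ⇒ 5 ⇒ 4; 8 ⇒ 3 ⇒ 2 ⇒ 1).** Aldehyde 7 is the silylated, oxidised form of diol 5, which is β-pinene 4 with two hydroxyls added syn to the exocyclic alkene. That addition sets the spiro configuration. Aryllithium 8 comes from bromide 3, made by acetal protection and bromination of 5-fluororesorcinol 1 through 2. The bromine sits where the carbonyl carbon will be attached, next to the fluorine that will become O1.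

## Alternatives that were turned down

**Alternative 1:** The benzene ring is made last. The C5–C6 bond is cut, leading to the fused 2-pyranone A2, a spiro dihydropyran with a 4-methyl-2-oxopentyl chain at C7. Forward, magnesium methoxide in methanol opens the lactone, the carbon between the two ketone carbonyls acylates the freed ester carbon (Claisen condensation), and enolisation gives arene A1.
- For: A1 has the isovaleryl group at C6 by construction and both phenols free, so no phenol protection is needed and the C6/C8 question does not arise for the acyl group. The ring forms under mild base. On these points it is stronger than the chosen route.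
- Against: A2 already contains the spiro ether, so the stereochemical problem is only moved into a less accessible heterocycle with a sensitive polyketone chain. Aldol closure modes of the opened chain compete with the Claisen mode. A1 must finally be formylated at C8 by electrophilic substitution, which exposes the ionisable ether and an ortho-hydroxyaryl ketone with an α-methylene group to acidic formylating agents.
- Comparison: the chosen route spends more protecting-group steps, but it reaches the ring system from 4 by predictable reactions and installs both carbonyls by lithiation.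

**Alternative 2:** The C6–C(acyl) and C7–O bonds are cut together. The precursors are silyl triflate A4 and chlorooxime A5. CsF converts A4 into the C6≡C7 aryne A6 and A5 into nitrile oxide A7, and their [3+2] cycloaddition gives benzisoxazole A3. Later N–O reduction and imine hydrolysis release the C6 ketone and the C7 phenol.
- For: the C5 alkoxy group polarises A6 so that the nitrile oxide oxygen should bond to C7, and the acyl group is carried in a robust masked form. For C6/C7 regiocontrol this is at least as good as directed lithiation.
- Against: the step does nothing for the spiro ring system. A4 needs the complete spirochroman, differentiated C5 and C7 oxygens and a silyl group placed selectively at C6, which is the same regiochemical problem one step earlier. C8 formylation and a reductive unmasking still follow.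
- Comparison: it would be longer than the chosen route, which solves ring system and spiro centre first and then needs only two lithiations.

**Alternative 3:** The C4–C4a and O1–C2 bonds are cut. Phenol aldehyde A9 and enal A10 (from ketone A11, the ozonolysis product of 4) condense under amine catalysis. Knoevenagel-type C-alkylation and dehydration are followed by oxa-6π ring closure to the 2H-chromene A8.
- For: the pyran ring and the spiro centre form in one step from two simple fragments, and the formyl group is present from the start. In step count this is clearly stronger than the chosen route.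
- Against: the spiro configuration depends on the facial preference of a reversible electrocyclisation. Closure anti to the gem-dimethyl bridge gives the right centre, but the epimer with the carbon chain anti to the bridge is probably the less strained, so equilibration can erode it. A8 then needs alkene hydrogenation beside a benzyl ether and an aryl aldehyde. The isovaleryl group must finally be placed at C6 of a formyl-deactivated ring by Lewis-acid acylation, in the presence of the ionisable ether.
- Comparison: the chosen route is longer, but the spiro centre is fixed by an irreversible dihydroxylation and never touched again, and C6 and C8 are addressed one at a time.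

Key step: step 9

## Route

Step 1
Reactants: 1 5-fluororesorcinol
Product: 2 1-fluoro-3,5-bis(methoxymethoxy)benzene
Conditions: MOMCl, i-Pr2NEt, CH2Cl2, 0 °C → rt
Reagents that add atoms: chloromethyl methyl ether, COCCl
Why: Williamson-type O-alkylation of both phenols by the reactive α-chloro ether. The methoxymethyl (MOM) ethers survive organolithiums, fluoride and radical conditions and later direct the ortho-lithiations.

Step 2
Reactants: 2 1-fluoro-3,5-bis(methoxymethoxy)benzene
Product: 3 2-bromo-1-fluoro-3,5-bis(methoxymethoxy)benzene
Conditions: NBS (1.0 equiv), MeCN, 0 °C → rt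
Reagents that add atoms: N-bromosuccinimide, O=C1CCC(=O)N1Br
Why: Electrophilic aromatic bromination. In 5-substituted resorcinol diethers the carbon para to one ether and ortho to the other (here next to fluorine) is more accessible than the carbon between the two ethers, and acid-free NBS with one equivalent should stop at the monobromide without harming the acetals.

Step 3
Reactants: 4 (1S,5S)-(−)-β-pinene
Product: 5 (1R,2S,5S)-2-(hydroxymethyl)-6,6-dimethylbicyclo[3.1.1]heptan-2-ol
Conditions: OsO4 (cat.), NMO, acetone/H2O, rt
Reagents that add atoms: N-methylmorpholine N-oxide, C[N+]1([O-])CCOCC1; water, O; OsO4 (catalytic oxygen carrier), O=[Os](=O)(=O)=O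
Why: Catalytic syn-dihydroxylation. OsO4 adds to the exocyclic alkene from the face anti to the gem-dimethyl bridge, so the tertiary hydroxyl ends up anti to the bridge and C10 syn to it. This is the O1–C2 configuration of the target; the bridgeheads are not involved.

Step 4
Reactants: 5 (1R,2S,5S)-2-(hydroxymethyl)-6,6-dimethylbicyclo[3.1.1]heptan-2-ol
Product: 6 (1R,2S,5S)-2-hydroxy-6,6-dimethylbicyclo[3.1.1]heptane-2-carbaldehyde
Conditions: (COCl)2, DMSO, CH2Cl2, −78 °C; Et3N, −78 → 0 °C
Reagents that add atoms: none
Why: Swern oxidation. Only the primary alcohol can be oxidised, activated DMSO does not cleave the glycol, and the quaternary α-carbon rules out enolisation; the crude aldehyde is silylated at once.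

Step 5
Reactants: 6 (1R,2S,5S)-2-hydroxy-6,6-dimethylbicyclo[3.1.1]heptane-2-carbaldehyde
Product: 7 (1R,2S,5S)-6,6-dimethyl-2-(triethylsilyloxy)bicyclo[3.1.1]heptane-2-carbaldehyde
Conditions: TESOTf, 2,6-lutidine, CH2Cl2, −78 → 0 °C
Reagents that add atoms: triethylsilyl trifluoromethanesulfonate, CC[Si](CC)(CC)OS(=O)(=O)C(F)(F)F
Why: Silylation with a silyl triflate is strong enough for the hindered tertiary hydroxyl, and the aldehyde has no α-hydrogen from which an enol silane could form. The silyl ether hides the hydroxyl from the aryllithium and is removed by fluoride when the alkoxide is needed.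

Step 6
Reactants: 3 2-bromo-1-fluoro-3,5-bis(methoxymethoxy)benzene; 7 (1R,2S,5S)-6,6-dimethyl-2-(triethylsilyloxy)bicyclo[3.1.1]heptane-2-carbaldehyde
Product: 9 [2-fluoro-4,6-bis(methoxymethoxy)phenyl][(1R,2S,5S)-6,6-dimethyl-2-(triethylsilyloxy)bicyclo[3.1.1]hept-2-yl]methanol as a mixture of carbinol epimers, via 2-fluoro-4,6-bis(methoxymethoxy)phenyllithium 8 (not isolated)
Conditions: 3, n-BuLi, THF, −78 °C; then 7, −78 °C; aq. NH4Cl at −78 °C
Reagents that add atoms: none
Why: Bromine–lithium exchange is faster than any deprotonation and puts lithium on the carbon flanked by fluorine and a MOM ether; at −78 °C this aryllithium should not lose LiF. 1,2-Addition to the non-enolisable aldehyde then gives the carbinol, whose new centre is removed in step 7.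

Step 7
Reactants: 9 [2-fluoro-4,6-bis(methoxymethoxy)phenyl][(1R,2S,5S)-6,6-dimethyl-2-(triethylsilyloxy)bicyclo[3.1.1]hept-2-yl]methanol
Product: 10 [2-fluoro-4,6-bis(methoxymethoxy)phenyl][(1R,2S,5S)-6,6-dimethyl-2-(triethylsilyloxy)bicyclo[3.1.1]hept-2-yl]methanone
Conditions: Dess–Martin periodinane, NaHCO3, CH2Cl2, rt
Reagents that add atoms: none
Why: Dess–Martin oxidation handles hindered benzylic alcohols under buffered, neutral conditions that leave the silyl ether and the acetals intact.

Step 8
Reactants: 10 [2-fluoro-4,6-bis(methoxymethoxy)phenyl][(1R,2S,5S)-6,6-dimethyl-2-(triethylsilyloxy)bicyclo[3.1.1]hept-2-yl]methanone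
Product: 12 4,6-bis(methoxymethoxy) spiro[benzofuran-2,2'-pinan]-3-one, via fluoro hydroxy ketone 11 (not isolated)
Conditions: Bu4NF, THF, 0 °C → 50 °C
Reagents that add atoms: none
Why: Fluoride cleaves the Si–O bond, and the tertiary alkoxide attacks the fluorine-bearing carbon ortho to the ketone in an intramolecular SNAr reaction (Meisenheimer intermediate, five-membered closure). Both acetal ethers are meta to that carbon and do not deactivate it. The bond from oxygen to the pinane is never broken, so the configuration from step 3 is retained.

Step 9
Reactants: 12 4,6-bis(methoxymethoxy) spiro[benzofuran-2,2'-pinan]-3-one; 13 trimethylsilyldiazomethane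
Product: 15 5,7-bis(methoxymethoxy) spiro[chroman-2,2'-pinan]-3-one, via 4-trimethylsilyl chroman-3-one 14 (not isolated)
Conditions: 13 (2 equiv), Sc(OTf)3 (20 mol %), toluene, 0 °C → rt; then K2CO3 (cat.), MeOH, rt
Reagents that add atoms: trimethylsilyldiazomethane (compound 13, supplies C4), C[Si](C)(C)C=[N+]=[N-]
Why: Sc(OTf)3 coordinates the C3 carbonyl oxygen of 12 and the nucleophilic diazo carbon of 13 adds to C3, which makes the C3–C4 bond and gives a scandium alkoxide carrying an α-silyl diazonium group. Nitrogen then leaves while the aryl carbon C4a shifts from C3 to the diazo-derived carbon, which makes the C4–C4a bond and restores the carbonyl at C3; this is a Tiffeneau–Demjanov-type homologation, and the closest known reaction is the Lewis-acid-promoted trimethylsilyldiazomethane ring expansion of indan-1-ones and tetral-1-ones to the β-aryl ketones. The six-membered ring is therefore not closed by a cyclisation but arises by enlargement of the furanone through insertion of one carbon into its C3–C4a bond. No stereocentre is created that survives: C4 of 14 carries silicon only until methanolysis turns it into CH2, and no bond to the spiro carbon is made or broken, so the configuration set in step 3 is carried through. The step needs aryl migration in preference to migration of the spiro carbon; the 2,4,6-trioxygenated ring stabilises the bridged transition state of the aryl shift, while the fully substituted, oxygen-bearing spiro carbon is inductively deactivated and can hardly align anti to the leaving nitrogen next to the bulky silyl group. It also needs a single insertion, which is secured because the product is held as the hindered α-silyl ketone until work-up. Because the spiro carbon stays α to a carbonyl throughout, the Lewis acid cannot ionise O1–C2 and the cyclobutane is safe. Should some migration of the spiro carbon occur, the carbonyl would sit at C4 and steps 10 to 12 would remove it just the same.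

Step 10
Reactants: 15 5,7-bis(methoxymethoxy) spiro[chroman-2,2'-pinan]-3-one
Product: 16 5,7-bis(methoxymethoxy) spiro[chroman-2,2'-pinan]-3-ol (C3 epimers)
Conditions: NaBH4, MeOH, 0 °C
Reagents that add atoms: none
Why: Hydride reduction of an unconjugated ketone. The ketone is reduced without storage because β-aryl ketones of this kind enolise and oxidise easily, and the C3 configuration is irrelevant.

Step 11
Reactants: 16 5,7-bis(methoxymethoxy) spiro[chroman-2,2'-pinan]-3-ol
Product: 17 O-[5,7-bis(methoxymethoxy) spiro[chroman-2,2'-pinan]-3-yl] S-methyl dithiocarbonate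
Conditions: NaH, imidazole (cat.), THF, 0 °C; CS2; then MeI, rt
Reagents that add atoms: carbon disulfide, S=C=S; iodomethane, CI
Why: Xanthate formation (alkoxide addition to CS2, then S-methylation) is the first half of the Barton–McCombie deoxygenation. It works on hindered secondary alcohols and uses only base, which ethers and acetals tolerate.

Step 12
Reactants: 17 O-[5,7-bis(methoxymethoxy) spiro[chroman-2,2'-pinan]-3-yl] S-methyl dithiocarbonate
Product: 18 5,7-bis(methoxymethoxy) spiro[chroman-2,2'-pinane]
Conditions: Bu3SnH, AIBN (cat.), toluene, 100 °C
Reagents that add atoms: none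
Why: Barton–McCombie deoxygenation: the stannyl radical adds to the thiocarbonyl, the C3–O bond breaks, and the secondary C3 radical takes hydrogen from Bu3SnH. The radical is one carbon removed from the cyclobutane and so cannot open it. A radical method is used because hydrazone-based or ionic deoxygenations would expel the α-aryloxy group or ionise C2.

Step 13
Reactants: 18 5,7-bis(methoxymethoxy) spiro[chroman-2,2'-pinane]; 19 3-methylbutanal
Product: 21 1-[5,7-bis(methoxymethoxy) spiro[chroman-2,2'-pinan]-6-yl]-3-methylbutan-1-ol (carbinol epimers), via 6-lithio chroman 20 (not isolated)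
Conditions: n-BuLi, TMEDA, THF, 0 °C; then 19, −78 → 0 °C; aq. NH4Cl
Reagents that add atoms: 3-methylbutanal (compound 19), CC(C)CC=O
Why: Directed ortho-metalation. C6–H lies between two MOM ethers that both chelate lithium, whereas C8–H has one such neighbour and the hindered ring oxygen, so deprotonation should occur at C6. The aryllithium then adds to the aldehyde at low temperature, where addition outruns enolisation.

Step 14
Reactants: 21 1-[5,7-bis(methoxymethoxy) spiro[chroman-2,2'-pinan]-6-yl]-3-methylbutan-1-ol
Product: 23 6-(1-hydroxy-3-methylbutyl)-5,7-bis(methoxymethoxy) spiro[chroman-2,2'-pinane]-8-carbaldehyde, via 8-lithio lithium alkoxide 22 (not isolated)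
Conditions: s-BuLi (2.5 equiv), TMEDA, THF, −78 → −20 °C; then DMF, −78 °C → rt; aq. NH4Cl
Reagents that add atoms: N,N-dimethylformamide, CN(C)C=O
Why: Directed ortho-metalation of the lithium alkoxide. The first equivalent of base removes the hydroxyl proton and the second the only remaining ring hydrogen, C8–H, which is flanked by the C7 MOM ether and O1; formylation with DMF follows. The formyl group thus enters under basic conditions, avoiding electrophilic formylation of an ortho-hydroxyaryl ketone next to the acid-labile ether.

Step 15
Reactants: 23 6-(1-hydroxy-3-methylbutyl)-5,7-bis(methoxymethoxy) spiro[chroman-2,2'-pinane]-8-carbaldehyde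
Product: 24 5,7-bis(methoxymethoxy)-6-(3-methylbutanoyl) spiro[chroman-2,2'-pinane]-8-carbaldehyde
Conditions: Dess–Martin periodinane, NaHCO3, CH2Cl2, rt
Reagents that add atoms: none
Why: Dess–Martin oxidation converts the benzylic alcohol into the ketone. Under anhydrous, buffered conditions the aldehyde is not oxidised further and the acetals and tertiary ether are not exposed to acid.

Step 16
Reactants: 24 5,7-bis(methoxymethoxy)-6-(3-methylbutanoyl) spiro[chroman-2,2'-pinane]-8-carbaldehyde
Product: 25 euglobal G3
Conditions: p-TsOH·H2O (cat.), MeOH, rt
Reagents that add atoms: none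
Why: Acid-catalysed transacetalisation transfers both MOM groups to methanol. Each is ortho to a carbonyl group, which makes it unusually labile, so catalytic acid at room temperature should suffice. O1 is conjugated to the para ketone and the ortho aldehyde and is only weakly basic, and the freed phenols are held in hydrogen bonds to the carbonyls.

## Compound list

1 | 5-fluororesorcinol | Oc1cc(O)cc(F)c1 | starting material
2 | 1-fluoro-3,5-bis(methoxymethoxy)benzene | COCOc1cc(F)cc(OCOC)c1 | intermediate
3 | 2-bromo-1-fluoro-3,5-bis(methoxymethoxy)benzene | COCOc1cc(F)c(Br)c(OCOC)c1 | intermediate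
4 | (1S,5S)-(−)-β-pinene | C=C1CC[C@H]2C[C@@H]1C2(C)C | starting material
5 | (1R,2S,5S)-2-(hydroxymethyl)-6,6-dimethylbicyclo[3.1.1]heptan-2-ol (tertiary OH anti to the gem-dimethyl bridge) | OC[C@@]1(CC[C@H]2C[C@@H]1C2(C)C)O | intermediate
6 | (1R,2S,5S)-2-hydroxy-6,6-dimethylbicyclo[3.1.1]heptane-2-carbaldehyde | O=C[C@@]1(CC[C@H]2C[C@@H]1C2(C)C)O | intermediate
7 | (1R,2S,5S)-6,6-dimethyl-2-(triethylsilyloxy)bicyclo[3.1.1]heptane-2-carbaldehyde | O=C[C@@]1(CC[C@H]2C[C@@H]1C2(C)C)O[Si](CC)(CC)CC | intermediate
8 | 2-fluoro-4,6-bis(methoxymethoxy)phenyllithium | [Li]c1c(F)cc(OCOC)cc1OCOC | intermediate (not isolated)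
9 | [2-fluoro-4,6-bis(methoxymethoxy)phenyl][(1R,2S,5S)-6,6-dimethyl-2-(triethylsilyloxy)bicyclo[3.1.1]hept-2-yl]methanol (carbinol epimers) | COCOc1cc(F)c(C(O)[C@@]2(CC[C@H]3C[C@@H]2C3(C)C)O[Si](CC)(CC)CC)c(OCOC)c1 | intermediate
10 | [2-fluoro-4,6-bis(methoxymethoxy)phenyl][(1R,2S,5S)-6,6-dimethyl-2-(triethylsilyloxy)bicyclo[3.1.1]hept-2-yl]methanone | COCOc1cc(F)c(C(=O)[C@@]2(CC[C@H]3C[C@@H]2C3(C)C)O[Si](CC)(CC)CC)c(OCOC)c1 | intermediate
11 | [2-fluoro-4,6-bis(methoxymethoxy)phenyl][(1R,2S,5S)-2-hydroxy-6,6-dimethylbicyclo[3.1.1]hept-2-yl]methanone | COCOc1cc(F)c(C(=O)[C@@]2(CC[C@H]3C[C@@H]2C3(C)C)O)c(OCOC)c1 | intermediate (not isolated)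
12 | 4,6-bis(methoxymethoxy) spiro[benzofuran-2,2'-pinan]-3-one (ring oxygen anti to the gem-dimethyl bridge) | COCOc1cc2c(c(OCOC)c1)C(=O)[C@@]1(CC[C@H]3C[C@@H]1C3(C)C)O2 | intermediate
13 | trimethylsilyldiazomethane | C[Si](C)(C)C=[N+]=[N-] | starting material
14 | 5,7-bis(methoxymethoxy)-4-(trimethylsilyl) spiro[chroman-2,2'-pinan]-3-one (C4 epimers) | COCOc1cc2c(c(OCOC)c1)C([Si](C)(C)C)C(=O)[C@@]1(CC[C@H]3C[C@@H]1C3(C)C)O2 | intermediate (not isolated)
15 | 5,7-bis(methoxymethoxy) spiro[chroman-2,2'-pinan]-3-one | COCOc1cc2c(c(OCOC)c1)CC(=O)[C@@]1(CC[C@H]3C[C@@H]1C3(C)C)O2 | intermediate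
16 | 5,7-bis(methoxymethoxy) spiro[chroman-2,2'-pinan]-3-ol (C3 epimers) | COCOc1cc2c(c(OCOC)c1)CC(O)[C@@]1(CC[C@H]3C[C@@H]1C3(C)C)O2 | intermediate
17 | O-[5,7-bis(methoxymethoxy) spiro[chroman-2,2'-pinan]-3-yl] S-methyl dithiocarbonate | COCOc1cc2c(c(OCOC)c1)CC(OC(=S)SC)[C@@]1(CC[C@H]3C[C@@H]1C3(C)C)O2 | intermediate
18 | 5,7-bis(methoxymethoxy) spiro[chroman-2,2'-pinane] | COCOc1cc2c(c(OCOC)c1)CC[C@@]1(CC[C@H]3C[C@@H]1C3(C)C)O2 | intermediate
19 | 3-methylbutanal | CC(C)CC=O | starting material
20 | 6-lithio-5,7-bis(methoxymethoxy) spiro[chroman-2,2'-pinane] | COCOc1cc2c(c(OCOC)c1[Li])CC[C@@]1(CC[C@H]3C[C@@H]1C3(C)C)O2 | intermediate (not isolated)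
21 | 1-[5,7-bis(methoxymethoxy) spiro[chroman-2,2'-pinan]-6-yl]-3-methylbutan-1-ol (carbinol epimers) | CC(C)CC(O)c1c(OCOC)cc2c(c1OCOC)CC[C@@]1(CC[C@H]3C[C@@H]1C3(C)C)O2 | intermediate
22 | lithium alkoxide of 21 lithiated at C8 | CC(C)CC(O[Li])c1c(OCOC)c([Li])c2c(c1OCOC)CC[C@@]1(CC[C@H]3C[C@@H]1C3(C)C)O2 | intermediate (not isolated)
23 | 6-(1-hydroxy-3-methylbutyl)-5,7-bis(methoxymethoxy) spiro[chroman-2,2'-pinane]-8-carbaldehyde (carbinol epimers) | CC(C)CC(O)c1c(OCOC)c(C=O)c2c(c1OCOC)CC[C@@]1(CC[C@H]3C[C@@H]1C3(C)C)O2 | intermediate
24 | 5,7-bis(methoxymethoxy)-6-(3-methylbutanoyl) spiro[chroman-2,2'-pinane]-8-carbaldehyde | CC(C)CC(=O)c1c(OCOC)c(C=O)c2c(c1OCOC)CC[C@@]1(CC[C@H]3C[C@@H]1C3(C)C)O2 | intermediate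
25 | euglobal G3 (spiro carbon R, pinane bridgeheads 1'R and 5'S; O1 anti to the gem-dimethyl bridge) | CC(C)CC(=O)c1c(O)c(C=O)c2c(c1O)CC[C@@]1(CC[C@H]3C[C@@H]1C3(C)C)O2 | target

## Step count and least certain steps

Total: 16 steps. Longest linear sequence: 14 steps (from 4 through steps 3–16); the arene branch from 1 runs through 13 steps (1, 2, 6–16).

**Step 9 (key step).** The C3 carbonyl of 12 is the end of a vinylogous carbonate (donation from O1 and both acetal ethers) and sits next to a quaternary carbon, so addition of 13 may be slow. Lewis-acid decomposition of 13, or chelation-assisted loss of the acetal ortho to the ketone, could then outrun it. Partial migration of the spiro carbon would be tolerated, as noted in the step. The fallback sets out from 12 and returns at 15. Dibromomethyllithium (CH2Br2, lithium 2,2,6,6-tetramethylpiperidide, THF, −78 °C) adds to the non-enolisable ketone to give the dibromomethyl carbinol F1. Two equivalents of n-BuLi at −78 °C → rt then form the alkoxide and exchange one bromine for lithium. The aryl group shifts to the carbenoid carbon with loss of LiBr, and protonation on work-up gives 15. This β-oxido carbenoid ring enlargement uses a much stronger nucleophile and no Lewis acid.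

**Step 13.** Deprotonation may occur partly at C8, which is also flanked by two oxygens, giving a mixture of regioisomeric carbinols. The fallback sets out from 18 and returns at 23. It fixes C8 first by electrophilic substitution, which in 5,7-dialkoxychromans prefers the less crowded C8. NBS in CH2Cl2 at −78 → 0 °C gives the 8-bromide F2. Bromine–lithium exchange (n-BuLi, THF, −78 °C) and DMF give the 8-aldehyde F3. Lithium N,N,N'-trimethylethylenediamide adds to F3 to give the α-amino alkoxide F4, which protects the aldehyde in the flask. n-BuLi then removes the only remaining ring hydrogen (C6–H), and addition of 19 followed by aqueous work-up gives 23.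

**Step 14.** Metalation of the electron-rich, alkoxide-bearing arene may be incomplete because of aggregation, so that 21 is recovered. The fallback sets out from 21 and returns at 25. Dess–Martin oxidation gives the ketone F5. Catalytic p-TsOH in MeOH removes the acetals to give the dihydroxy ketone F6, identical with A1. Rieche formylation (Cl2CHOMe, TiCl4, CH2Cl2, −20 °C) at the only free ring position then gives 25. This is known chemistry for acylphloroglucinols, but it exposes the tertiary ether to a strong Lewis acid, which is why it is not the first choice.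

**Step 16.** Acid-induced heterolysis of O1–C2, assisted by the cyclobutane, may compete with acetal cleavage, because the doubly acylated aryloxide is a good leaving group. The fallback sets out from 24 and returns at 25 without a Brønsted acid. TMSOTf with 2,2'-bipyridyl in CH2Cl2 at 0 °C transfers the methoxymethyl groups to the bipyridyl and leaves the bis(trimethylsilyl) ether F7. Water then hydrolyses F7 to 25.

**Step 6.** Addition of the doubly ortho-substituted aryllithium to the neopentyl-type aldehyde may be slow at −78 °C, the temperature needed to prevent loss of LiF. The silyl group may also shift from the tertiary oxygen to the new alkoxide, which would block step 7. The fallback sets out from 6 and returns at 12. The unprotected aldehyde 6 is treated with 8 (2.2 equiv, THF, −78 °C); the first equivalent forms the alkoxide and the second adds to the smaller aldehyde, giving the diol F8. Swern oxidation of the secondary alcohol gives 11, which is isolated here and closed to 12 with K2CO3 in DMF at 60 °C.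

## Further compounds

F1 | step 9 | 3-(dibromomethyl)-3-hydroxy-4,6-bis(methoxymethoxy) spiro[benzofuran-2,2'-pinane] (C3 epimers) | COCOc1cc2c(c(OCOC)c1)C(O)(C(Br)Br)[C@@]1(CC[C@H]3C[C@@H]1C3(C)C)O2
F2 | step 13 | 8-bromo-5,7-bis(methoxymethoxy) spiro[chroman-2,2'-pinane] | COCOc1c(Br)c2c(c(OCOC)c1)CC[C@@]1(CC[C@H]3C[C@@H]1C3(C)C)O2
F3 | step 13 | 5,7-bis(methoxymethoxy) spiro[chroman-2,2'-pinane]-8-carbaldehyde | COCOc1c(C=O)c2c(c(OCOC)c1)CC[C@@]1(CC[C@H]3C[C@@H]1C3(C)C)O2
F4 | step 13 | lithium α-amino alkoxide from F3 and lithium N,N,N'-trimethylethylenediamide | COCOc1c(C(O[Li])N(C)CCN(C)C)c2c(c(OCOC)c1)CC[C@@]1(CC[C@H]3C[C@@H]1C3(C)C)O2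
F5 | step 14 | 5,7-bis(methoxymethoxy)-6-(3-methylbutanoyl) spiro[chroman-2,2'-pinane] | CC(C)CC(=O)c1c(OCOC)cc2c(c1OCOC)CC[C@@]1(CC[C@H]3C[C@@H]1C3(C)C)O2
F6 | step 14 | 5,7-dihydroxy-6-(3-methylbutanoyl) spiro[chroman-2,2'-pinane] | CC(C)CC(=O)c1c(O)cc2c(c1O)CC[C@@]1(CC[C@H]3C[C@@H]1C3(C)C)O2
F7 | step 16 | 6-(3-methylbutanoyl)-5,7-bis(trimethylsilyloxy) spiro[chroman-2,2'-pinane]-8-carbaldehyde | CC(C)CC(=O)c1c(O[Si](C)(C)C)c(C=O)c2c(c1O[Si](C)(C)C)CC[C@@]1(CC[C@H]3C[C@@H]1C3(C)C)O2
F8 | step 6 | [2-fluoro-4,6-bis(methoxymethoxy)phenyl][(1R,2S,5S)-2-hydroxy-6,6-dimethylbicyclo[3.1.1]hept-2-yl]methanol (carbinol epimers) | COCOc1cc(F)c(C(O)[C@@]2(CC[C@H]3C[C@@H]2C3(C)C)O)c(OCOC)c1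
A1 | alternative 1 | 5,7-dihydroxy-6-(3-methylbutanoyl) spiro[chroman-2,2'-pinane] (8-deformyl euglobal G3) | CC(C)CC(=O)c1c(O)cc2c(c1O)CC[C@@]1(CC[C@H]3C[C@@H]1C3(C)C)O2
A2 | alternative 1 | 7-(4-methyl-2-oxopentyl)-3,4-dihydro spiro[pyrano[4,3-b]pyran-2,2'-pinan]-5-one | CC(C)CC(=O)CC1=CC2=C(C(=O)O1)CC[C@@]1(CC[C@H]3C[C@@H]1C3(C)C)O2
A3 | alternative 2 | 3-isobutyl-1,2-benzisoxazole fused across C6–C7 of 5-(methoxymethoxy) spiro[chroman-2,2'-pinane] | CC(C)Cc1noc2cc3c(c(OCOC)c12)CC[C@@]1(CC[C@H]2C[C@@H]1C2(C)C)O3
A4 | alternative 2 | 5-(methoxymethoxy)-6-(trimethylsilyl) spiro[chroman-2,2'-pinan]-7-yl trifluoromethanesulfonate | COCOc1c([Si](C)(C)C)c(OS(=O)(=O)C(F)(F)F)cc2c1CC[C@@]1(CC[C@H]3C[C@@H]1C3(C)C)O2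
A5 | alternative 2 | N-hydroxy-3-methylbutanimidoyl chloride | CC(C)CC(Cl)=NO
A6 | alternative 2 | 6,7-didehydro-5-(methoxymethoxy) spiro[chroman-2,2'-pinane] (aryne) | COCOC1=C2CC[C@@]3(CC[C@H]4C[C@@H]3C4(C)C)OC2=CC#C1
A7 | alternative 2 | 3-methylbutanenitrile oxide | CC(C)CC#[N+][O-]
A8 | alternative 3 | 5-benzyloxy-7-hydroxy-8-formyl spiro[2H-chromene-2,2'-pinane] | O=Cc1c(O)cc(OCc2ccccc2)c2C=C[C@@]3(CC[C@H]4C[C@@H]3C4(C)C)Oc12
A9 | alternative 3 | 4-benzyloxy-2,6-dihydroxybenzaldehyde | O=Cc1c(O)cc(OCc2ccccc2)cc1O
A10 | alternative 3 | 2-[(1R,5S)-6,6-dimethylbicyclo[3.1.1]hept-2-ylidene]acetaldehyde (alkene geometry open) | O=CC=C1CC[C@H]2C[C@@H]1C2(C)C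
A11 | alternative 3 | (1R,5S)-nopinone | O=C1CC[C@H]2C[C@@H]1C2(C)C
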